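Remark: benzofuran numbering is used throughout (O1, C2, C3, C3a to C7a; C9 is the CH2O carbon on C3); ring A is the benzo ring, ring B the aryl ring on C2, ring C the benzoate ring. The sense of induction of the chiral acid in step 9 cannot be predicted for a stilbene, so it is assumed that a first trial identifies the catalyst antipode that leads to the (4R,5R)-dioxane, both antipodes being equally accessible.

## The problem

The target 22 is a 2-aryl-2,3-dihydrobenzofuran neolignan. Ring A carries a methoxy group at C7 and a (Z)-3-oxoprop-1-enyl chain at C5; the dihydrofuran ring carries the guaiacyl ring B at C2 and, at C3, the one-carbon arm C9 as a 4-hydroxybenzoate. The two adjacent stereocentres are (2S,3R), with ring B and the C9 arm trans. C2 is benzylic, bound to O1 and para to the oxygen of ring B, so its C–O bond can be ionised and re-formed under acid and then settles trans to the C3 substituent. C3 has no such pathway, so it must be set absolutely and can then control C2, not the reverse. The (Z)-enal is the most fragile group (Z to E isomerisation by acid, base, nucleophiles or light, and conjugate addition), followed by the primary benzoate, the two free phenols and the benzylic aryl ether C2–O1, so the enal must appear late. The enabling feature is the C9–C3–C2 unit: C9 is a single oxygenated carbon on C3 and the neighbouring benzylic C2 also bears oxygen, which is the 1,3-dioxygen pattern that formaldehyde lays across the C2=C3 bond of a stilbene in a Prins reaction. Ring B, with oxygen para to C2, polarises such a stilbene so that the electrophilic carbon goes to C3 and oxygen to C2; the resulting 1,3-dioxane is not a ring of 22, but its benzylic C2–O bond is the one that acid can exchange for O1.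

## Retrosynthesis

**Enal and ring B phenol.** The Si–O bond of the ring B silyl ether is cut last (22 from 21). The enal is traced through the (Z)-allylic alcohol 20 to the arylalkyne 19, which is cut at the C5–C(sp) bond into aryl bromide 17 and prop-2-yn-1-ol 18. A Z-selective carbonyl olefination of a C5 aldehyde would give an ester and demand further redox steps. The alkyne route fixes the geometry by syn addition of hydrogen and asks of ring A only a bromine atom, which is inert in every earlier step. The forward steps must couple an electron-rich aryl bromide, stop hydrogenation at the alkene, and oxidise and desilylate without Z to E isomerisation.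

**Benzoate.** The C9–O acyl bond of 17 is cut to the primary alcohol 15 and 4-hydroxybenzoic acid 16. Acylation after the acid-mediated ring chemistry keeps an ester carbonyl away from the C2 cation, where it could participate. Acylation before the alkyne coupling means that 15 has a single aliphatic hydroxyl group. A Mitsunobu esterification allows 16 to be used unprotected, because its carboxylic acid and not its phenol is the pronucleophile.

**Ring switch.** In 15 the O1–C2 bond is cut and C2 is reconnected to the oxygen of a formaldehyde acetal that bridges to the C9 oxygen. This gives the phenolic trans-4,5-diaryl-1,3-dioxane 13; the forward reaction passes through the hemiformal 14. This cut is preferred to cuts at C3–C3a or C2–C3 because C2 is self-correcting: any precursor with C3 set and an ionisable oxygen on C2 should close trans. The forward step must ionise the benzylic C–O bond, not the acetal carbon, and leave the C3–H bond alone. Phenol 13 comes from its allyl carbonate 12 by palladium-catalysed deallylation.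

**Prins disconnection.** In 12 the C3–C9 bond, the C2–O bond and the acetal C–O bond are cut. This leaves the (E)-stilbene 10 and two molecules of formaldehyde, both drawn from paraformaldehyde 11: one becomes C9 with its oxygen, the other the acetal CH2O. An aldol cut at C2–C3 would need a ring A arylacetic acid, an auxiliary and a reduction. The Prins cut removes one ring, one skeletal bond and both stereocentres at once and leaves an achiral alkene. Keeping the ring A oxygen acylated, instead of letting a free phenol end the Prins reaction, keeps ring A electron-poor. The forward reaction must form the C–C bond at C3, choose one enantioface, and tolerate the silyl ether, the carbonate and the bromide.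

**Stilbene.** The C2=C3 bond of 10 is cut by a Horner–Wadsworth–Emmons disconnection. An aryl carbonate would not survive a phosphonate anion, so 10 is traced to phenol 9 and its methoxymethyl ether 8, and 8 to phosphonate 5 and aldehyde 7. The phosphonate is placed on the ring B half because the ring A half is commercially available as an aldehyde. The semi-stabilised benzylic anion should give the (E)-alkene.

**Building blocks.** Aldehyde 7 is the methoxymethyl ether of 5-bromo-2-hydroxy-3-methoxybenzaldehyde 6. Phosphonate 5 comes from vanillin 1 by silylation (2), reduction (3), bromination (4) and a Michaelis–Arbuzov reaction. All carbon of 22 then derives from 1, 6, 11, 16 and 18.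

## Roads not taken

Alternative 1: The cut is at the C2–ring B bond and the C3–C3a bond, with O1–C7a closed afterwards.
- **Forward key step:** the ate complex of the (E)-alkenyl boronate A1 and the aryllithium A2 would react with the ring A triflate A3 under Pd(OAc)2 and MandyPhos. The guaiacyl group shifts from boron to C2 while ring A is delivered to C3 on the opposite face, giving the syn boronate A4. Oxidation of the C–B bond and displacement of fluoride by the alkoxide would then close the dihydrofuran ring.
- **Merits:** a known catalytic enantioselective reaction class, both stereocentres set in one stereospecific event, and three simple components.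
- **Weak points:** β-substituted alkenyl boronates are the least reliable substrates of this coupling, since direct cross-coupling of the ate complex competes. A3 needs several steps. Fluoride displacement on a ring with a methoxy group beside the fluorine and only a para ester as activator needs strong base, which endangers the silyl ethers. C2 is fixed by stereoretention, so an imperfect diastereomer ratio cannot be corrected. The C5 ester must still be taken to the (Z)-enal by reduction, Z-olefination and redox steps.
- **Comparison:** this road has the better-founded enantiocontrol. Against it the chosen plan sets commodity starting materials (1, 6, 11), the need for catalyst control at only one stereocentre with the other self-correcting, and a shorter path from the bromide of 17 to the enal.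

Alternative 2: The cut is at C3–C3a and O1–C7a in a single operation.
- **Forward key step:** aryl iodide A5 and the cis-glycidate A6 would react under Pd(OAc)2, norbornene, a triarylphosphine and K2CO3. The palladacycle formed at C3a opens the epoxide at its ester-bearing carbon with inversion, norbornene is extruded, and the alkoxide couples at C7a to give the trans diester A7.
- **Merits:** the shortest route to the bicyclic core, chirality from an easily made epoxide, and a simple arene partner.
- **Weak points:** this annulation is established for terminal epoxides. In A6 the palladacycle must attack the hindered α-carbon of a 2,3-disubstituted epoxide whose other carbon is a para-oxygenated benzylic position, prone to ionise or rearrange under hot basic conditions. A7 then carries three acyl groups (C3 ethyl ester, C5 methyl ester, pivalate) that must be told apart to reduce only the C3 ester to the C9 alcohol, and the C5 ester must still become the (Z)-enal.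
- **Comparison:** if the annulation worked, this road would reach the core in fewer steps than the chosen plan, and its key step is no more speculative than step 9. The chosen plan sets against it that C9 arrives at the alcohol oxidation level and that bromine is the only handle on ring A, so no ester differentiation is needed.

Alternative 3: The cut is at O1–C2 alone, with a change of oxidation level at C2.
- **Forward key step:** DDQ would oxidise the 4-alkyl-2-methoxyphenol of the diarylpropyl benzoate A8 to its para-quinone methide at C2, and the ring A phenol would add to C2 to close the ring trans to the C3 arm, giving A9.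
- **Merits:** the same C3-controlled trans closure as step 11, but without a temporary ring. The single stereocentre of A8 can be set by auxiliary-controlled enolate alkylation, and the benzoate is already in place.
- **Weak points:** A8 has two free phenols and the oxidant must select ring B. A9 keeps a free para-hydroxybenzylic ether that DDQ can oxidise again, towards the benzofuran. Making A8 (auxiliary attachment, alkylation, reductive removal, acylation of the alcohol beside two phenols) takes more steps than stilbene 10. The ring B phenol must afterwards be protected or carried free through the coupling and the MnO2 oxidation.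
- **Comparison:** in certainty of absolute configuration this road is superior. The chosen plan sets against it a catalytic asymmetric C–C bond formation that brings in C9 and the C3 configuration in one step from an achiral alkene, a non-oxidative ring closure, and a protecting-group pattern that lasts to the end.

Key step: step 9

## Route

Step 1
Reactants: 1 vanillin (4-hydroxy-3-methoxybenzaldehyde)
Product: 2 3-methoxy-4-(triisopropylsilyloxy)benzaldehyde
Conditions: i-Pr3SiCl, imidazole, DMF, 23 °C
Reagents that add atoms: triisopropylsilyl chloride, CC(C)[Si](Cl)(C(C)C)C(C)C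
Why: Silylation of a phenol; the bulky aryl silyl ether should survive hydride, NaH, dilute acid, BF3·OEt2 and palladium catalysis, is cleaved by fluoride at the end, and as a para donor supports the C2 cation in steps 9 and 11.

Step 2
Reactants: 2 3-methoxy-4-(triisopropylsilyloxy)benzaldehyde
Product: 3 [3-methoxy-4-(triisopropylsilyloxy)phenyl]methanol
Conditions: NaBH4, MeOH, 0 °C
Reagents that add atoms: none
Why: Borohydride reduction of an aryl aldehyde to the benzylic alcohol; the aryl silyl ether is inert to NaBH4 at 0 °C.

Step 3
Reactants: 3 [3-methoxy-4-(triisopropylsilyloxy)phenyl]methanol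
Product: 4 [4-(bromomethyl)-2-methoxyphenoxy]triisopropylsilane
Conditions: PBr3, Et2O, 0 °C
Reagents that add atoms: phosphorus tribromide, BrP(Br)Br
Why: Conversion of a benzylic alcohol into the bromide through its phosphite ester; the reactive para-oxygenated benzyl bromide is used at once in step 4.

Step 4
Reactants: 4 [4-(bromomethyl)-2-methoxyphenoxy]triisopropylsilane
Product: 5 diethyl [3-methoxy-4-(triisopropylsilyloxy)benzyl]phosphonate
Conditions: P(OEt)3 (neat), 120 °C
Reagents that add atoms: triethyl phosphite, CCOP(OCC)OCC
Why: Michaelis–Arbuzov reaction of a benzylic bromide; bromoethane distils off and the neutral conditions leave the silyl ether intact.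

Step 5
Reactants: 6 5-bromo-2-hydroxy-3-methoxybenzaldehyde
Product: 7 5-bromo-3-methoxy-2-(methoxymethoxy)benzaldehyde
Conditions: MeOCH2Cl, i-Pr2NEt, CH2Cl2, 0 → 23 °C
Reagents that add atoms: chloromethyl methyl ether, COCCl
Why: O-alkylation of the phenol as its methoxymethyl ether, so that no phenoxide deactivates the aldehyde or consumes base in step 6.

Step 6
Reactants: 5 diethyl [3-methoxy-4-(triisopropylsilyloxy)benzyl]phosphonate; 7 5-bromo-3-methoxy-2-(methoxymethoxy)benzaldehyde
Product: 8 [4-[(E)-2-[5-bromo-3-methoxy-2-(methoxymethoxy)phenyl]ethenyl]-2-methoxyphenoxy]triisopropylsilane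
Conditions: NaH, 15-crown-5 (cat.), THF, 0 → 23 °C
Reagents that add atoms: none
Why: Horner–Wadsworth–Emmons olefination; the semi-stabilised benzylic phosphonate anion and an aryl aldehyde should give the (E)-stilbene through reversible addition and elimination from the more stable anti intermediate.

Step 7
Reactants: 8 [4-[(E)-2-[5-bromo-3-methoxy-2-(methoxymethoxy)phenyl]ethenyl]-2-methoxyphenoxy]triisopropylsilane
Product: 9 4-bromo-2-methoxy-6-[(E)-2-[3-methoxy-4-(triisopropylsilyloxy)phenyl]ethenyl]phenol
Conditions: HCl (aq., 3 equiv), MeOH/THF, 40 °C
Reagents that add atoms: none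
Why: Acid-catalysed acetal exchange with methanol removes the methoxymethyl ether; the aryl triisopropylsilyl ether is stable to dilute methanolic HCl, which is also too weak to protonate the stilbene.

Step 8
Reactants: 9 4-bromo-2-methoxy-6-[(E)-2-[3-methoxy-4-(triisopropylsilyloxy)phenyl]ethenyl]phenol
Product: 10 allyl 4-bromo-2-methoxy-6-[(E)-2-[3-methoxy-4-(triisopropylsilyloxy)phenyl]ethenyl]phenyl carbonate
Conditions: allyl chloroformate, pyridine, CH2Cl2, 0 °C
Reagents that add atoms: allyl chloroformate, C=CCOC(=O)Cl
Why: O-acylation of the phenol to the aryl allyl carbonate, which makes ring A electron-poor for step 9 and can later be removed under neutral conditions.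

Step 9
Reactants: 10 allyl 4-bromo-2-methoxy-6-[(E)-2-[3-methoxy-4-(triisopropylsilyloxy)phenyl]ethenyl]phenyl carbonate; 11 paraformaldehyde (supplies the first CH2O unit, which becomes C9 and its oxygen)
Product: 12 allyl 4-bromo-2-methoxy-6-[(4R,5R)-4-[3-methoxy-4-(triisopropylsilyloxy)phenyl]-1,3-dioxan-5-yl]phenyl carbonate (trans)
Conditions: (CH2O)n (6 equiv), confined chiral imidodiphosphorimidate Brønsted acid (N-triflyl groups, 3,3′-diaryl-BINOL backbones; 5 mol %), cyclohexane/CHCl3, 25 °C
Reagents that add atoms: formaldehyde (the second CH2O unit, drawn from the same paraformaldehyde 11; it becomes the acetal CH2 between the two ring oxygens and the oxygen bound to C2), C=O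
Why: Proposed new method: the confined acid protonates formaldehyde inside its chiral pocket, and this electrophile bonds through carbon to C3 of the stilbene (first CH2O unit, which becomes C9 and its oxygen), so that positive charge develops at C2 where the para-silyloxy ring B stabilises it, while ring A is made electron-poor by its carbonate and bromine; a second CH2O unit is taken up at the C9 oxygen as a hemiformal, whose terminal oxygen then bonds to C2. The closest known reactions are the confined-acid catalysed asymmetric Prins reaction of styrenes with paraformaldehyde to 4-aryl-1,3-dioxanes and the classical Prins dioxane synthesis from 1-arylpropenes; a 1,2-diaryl alkene has not been used in the asymmetric version. The 1,3-dioxane is the only ring closed: C2–O bond formation is a 6-exo-trig capture of the benzylic, quinoid cation by the hemiformal oxygen, and in the concerted, strongly asynchronous limit the whole event is a suprafacial addition of a CH2–O–CH2–O unit across C2=C3. C5 of the dioxane (C3 of the target, R) is set by the catalyst, whose chiral anion pocket lets the electrophile reach only one enantioface at C3. C4 of the dioxane (C2 of the target) follows from suprafacial addition to the (E)-alkene and from the diequatorial preference of the trans isomer, and since step 11 ionises this centre again a cis component would converge to the same product. The step needs regioselectivity (C–C bond at C3, secured by the electronic difference between the two rings), enantioface selectivity at C3 (catalyst control, unproven for stilbenes) and chemoselectivity over hydroxymethylation of ring B and over the allyl group (the donor-substituted conjugated alkene is the most nucleophilic π-system, and the allyl alkene is deactivated by the carbonate oxygen).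

Step 10
Reactants: 12 allyl 4-bromo-2-methoxy-6-[(4R,5R)-4-[3-methoxy-4-(triisopropylsilyloxy)phenyl]-1,3-dioxan-5-yl]phenyl carbonate
Product: 13 4-bromo-2-methoxy-6-[(4R,5R)-4-[3-methoxy-4-(triisopropylsilyloxy)phenyl]-1,3-dioxan-5-yl]phenol
Conditions: Pd(PPh3)4 (3 mol %), morpholine, THF, 23 °C
Reagents that add atoms: none
Why: Tsuji–Trost deallylation: zerovalent palladium ionises the allyl carbonate, CO2 is lost and morpholine traps the allyl group; oxidative addition into the electron-rich aryl bromide does not compete at room temperature with PPh3 as ligand, and no stereocentre is touched.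

Step 11
Reactants: 13 4-bromo-2-methoxy-6-[(4R,5R)-4-[3-methoxy-4-(triisopropylsilyloxy)phenyl]-1,3-dioxan-5-yl]phenol
Product: 15 [(2S,3R)-5-bromo-7-methoxy-2-[3-methoxy-4-(triisopropylsilyloxy)phenyl]-2,3-dihydro-1-benzofuran-3-yl]methanol, via C9 hemiformal 14 (not isolated)
Conditions: BF3·OEt2 (0.3 equiv), CH2Cl2, −40 → 0 °C; then MeOH, aq. NaHCO3
Reagents that add atoms: none
Why: Lewis-acid benzylic C–O heterolysis (SN1) at the para-silyloxybenzyl acetal oxygen, the mode known from acid solvolysis and ionic hydrogenation of 4-aryl-1,3-dioxanes, gives a C2 cation that the ring A phenol captures in a 5-exo closure, the same benzylic-cation cyclisation that turns 1-aryl-2-(2-hydroxyaryl)propane-1,3-diols into trans-2-aryl-dihydrobenzofurans. C2 is set S, trans to the C9 arm, by attack anti to the C3 substituent and by equilibration under the acid (a net inversion at C2 relative to the trans dioxane), while C3 is not involved. The hemiformal 14 should lose formaldehyde in the methanolic bicarbonate quench.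

Step 12
Reactants: 15 [(2S,3R)-5-bromo-7-methoxy-2-[3-methoxy-4-(triisopropylsilyloxy)phenyl]-2,3-dihydro-1-benzofuran-3-yl]methanol; 16 4-hydroxybenzoic acid
Product: 17 [(2S,3R)-5-bromo-7-methoxy-2-[3-methoxy-4-(triisopropylsilyloxy)phenyl]-2,3-dihydro-1-benzofuran-3-yl]methyl 4-hydroxybenzoate
Conditions: PPh3, DIAD, 16 (1.5 equiv), THF, 0 → 23 °C
Reagents that add atoms: none
Why: Mitsunobu esterification; the carboxylic acid of 16 is far more acidic than its phenol and is the pronucleophile, so phenolic acids esterify primary alcohols chemoselectively without protection. Substitution takes place at the primary carbon C9, so no stereocentre is touched.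

Step 13
Reactants: 17 [(2S,3R)-5-bromo-7-methoxy-2-[3-methoxy-4-(triisopropylsilyloxy)phenyl]-2,3-dihydro-1-benzofuran-3-yl]methyl 4-hydroxybenzoate; 18 prop-2-yn-1-ol
Product: 19 [(2S,3R)-5-(3-hydroxyprop-1-yn-1-yl)-7-methoxy-2-[3-methoxy-4-(triisopropylsilyloxy)phenyl]-2,3-dihydro-1-benzofuran-3-yl]methyl 4-hydroxybenzoate
Conditions: Pd(PhCN)2Cl2 (3 mol %), [HP(t-Bu)3]BF4, CuI, i-Pr2NH, 1,4-dioxane, 23 → 40 °C
Reagents that add atoms: none
Why: Sonogashira coupling; a bulky electron-rich trialkylphosphine lets electron-rich aryl bromides couple near room temperature, and free phenols, alcohols and the benzoate are tolerated by the amine base.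

Step 14
Reactants: 19 [(2S,3R)-5-(3-hydroxyprop-1-yn-1-yl)-7-methoxy-2-[3-methoxy-4-(triisopropylsilyloxy)phenyl]-2,3-dihydro-1-benzofuran-3-yl]methyl 4-hydroxybenzoate
Product: 20 [(2S,3R)-5-[(1Z)-3-hydroxyprop-1-en-1-yl]-7-methoxy-2-[3-methoxy-4-(triisopropylsilyloxy)phenyl]-2,3-dihydro-1-benzofuran-3-yl]methyl 4-hydroxybenzoate
Conditions: H2 (1 atm), Pd/CaCO3 poisoned with Pb(OAc)2, quinoline, EtOAc, 23 °C
Reagents that add atoms: none
Why: Lindlar-type semi-hydrogenation; syn delivery of hydrogen on the poisoned surface should give the (Z)-alkene, no aryl halide remains, and the benzylic C–O bonds are not hydrogenolysed on this catalyst.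

Step 15
Reactants: 20 [(2S,3R)-5-[(1Z)-3-hydroxyprop-1-en-1-yl]-7-methoxy-2-[3-methoxy-4-(triisopropylsilyloxy)phenyl]-2,3-dihydro-1-benzofuran-3-yl]methyl 4-hydroxybenzoate
Product: 21 [(2S,3R)-7-methoxy-2-[3-methoxy-4-(triisopropylsilyloxy)phenyl]-5-[(1Z)-3-oxoprop-1-en-1-yl]-2,3-dihydro-1-benzofuran-3-yl]methyl 4-hydroxybenzoate
Conditions: MnO2 (activated, excess), CH2Cl2, 23 °C, dark
Reagents that add atoms: none
Why: Heterogeneous allylic oxidation under neutral conditions, which converts (Z)-cinnamyl alcohols into (Z)-enals with retention of geometry; the electron-poor phenol of ring C and the silyl ether should be inert.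

Step 16
Reactants: 21 [(2S,3R)-7-methoxy-2-[3-methoxy-4-(triisopropylsilyloxy)phenyl]-5-[(1Z)-3-oxoprop-1-en-1-yl]-2,3-dihydro-1-benzofuran-3-yl]methyl 4-hydroxybenzoate
Product: 22 [(2S,3R)-2-(4-hydroxy-3-methoxyphenyl)-7-methoxy-5-[(1Z)-3-oxoprop-1-en-1-yl]-2,3-dihydro-1-benzofuran-3-yl]methyl 4-hydroxybenzoate (CNP0400980.1)
Conditions: Bu4NF, AcOH (1:1), THF, 0 °C, dark
Reagents that add atoms: none
Why: Fluoride cleavage of the aryl silyl ether; buffering with acetic acid keeps the medium near neutral so that neither the benzoate nor the (Z)-enal should be attacked, and the product is handled cold and in the dark.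

## Compound list

1 | vanillin (4-hydroxy-3-methoxybenzaldehyde) | COc1cc(C=O)ccc1O | starting material
2 | 3-methoxy-4-(triisopropylsilyloxy)benzaldehyde | COc1cc(C=O)ccc1O[Si](C(C)C)(C(C)C)C(C)C | intermediate
3 | [3-methoxy-4-(triisopropylsilyloxy)phenyl]methanol | COc1cc(CO)ccc1O[Si](C(C)C)(C(C)C)C(C)C | intermediate
4 | [4-(bromomethyl)-2-methoxyphenoxy]triisopropylsilane | COc1cc(CBr)ccc1O[Si](C(C)C)(C(C)C)C(C)C | intermediate
5 | diethyl [3-methoxy-4-(triisopropylsilyloxy)benzyl]phosphonate | CCOP(=O)(Cc1ccc(O[Si](C(C)C)(C(C)C)C(C)C)c(OC)c1)OCC | intermediate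
6 | 5-bromo-2-hydroxy-3-methoxybenzaldehyde | COc1cc(Br)cc(C=O)c1O | starting material
7 | 5-bromo-3-methoxy-2-(methoxymethoxy)benzaldehyde | COCOc1c(OC)cc(Br)cc1C=O | intermediate
8 | [4-[(E)-2-[5-bromo-3-methoxy-2-(methoxymethoxy)phenyl]ethenyl]-2-methoxyphenoxy]triisopropylsilane | COCOc1c(OC)cc(Br)cc1/C=C/c1ccc(O[Si](C(C)C)(C(C)C)C(C)C)c(OC)c1 | intermediate
9 | 4-bromo-2-methoxy-6-[(E)-2-[3-methoxy-4-(triisopropylsilyloxy)phenyl]ethenyl]phenol | COc1cc(/C=C/c2cc(Br)cc(OC)c2O)ccc1O[Si](C(C)C)(C(C)C)C(C)C | intermediate
10 | allyl 4-bromo-2-methoxy-6-[(E)-2-[3-methoxy-4-(triisopropylsilyloxy)phenyl]ethenyl]phenyl carbonate | COc1cc(/C=C/c2cc(Br)cc(OC)c2OC(=O)OCC=C)ccc1O[Si](C(C)C)(C(C)C)C(C)C | intermediate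
11 | paraformaldehyde (polymeric formaldehyde, reacts as CH2O; two units enter 12) | C=O | starting material
12 | allyl 4-bromo-2-methoxy-6-[(4R,5R)-4-[3-methoxy-4-(triisopropylsilyloxy)phenyl]-1,3-dioxan-5-yl]phenyl carbonate | COc1cc([C@@H]2OCOC[C@H]2c3cc(Br)cc(OC)c3OC(=O)OCC=C)ccc1O[Si](C(C)C)(C(C)C)C(C)C | intermediate
13 | 4-bromo-2-methoxy-6-[(4R,5R)-4-[3-methoxy-4-(triisopropylsilyloxy)phenyl]-1,3-dioxan-5-yl]phenol | COc1cc([C@@H]2OCOC[C@H]2c3cc(Br)cc(OC)c3O)ccc1O[Si](C(C)C)(C(C)C)C(C)C | intermediate
14 | [[(2S,3R)-5-bromo-7-methoxy-2-[3-methoxy-4-(triisopropylsilyloxy)phenyl]-2,3-dihydro-1-benzofuran-3-yl]methoxy]methanol (C9 hemiformal, not isolated) | COc1cc([C@H]2Oc3c(OC)cc(Br)cc3[C@@H]2COCO)ccc1O[Si](C(C)C)(C(C)C)C(C)C | intermediate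
15 | [(2S,3R)-5-bromo-7-methoxy-2-[3-methoxy-4-(triisopropylsilyloxy)phenyl]-2,3-dihydro-1-benzofuran-3-yl]methanol | COc1cc([C@H]2Oc3c(OC)cc(Br)cc3[C@@H]2CO)ccc1O[Si](C(C)C)(C(C)C)C(C)C | intermediate
16 | 4-hydroxybenzoic acid | O=C(O)c1ccc(O)cc1 | starting material
17 | [(2S,3R)-5-bromo-7-methoxy-2-[3-methoxy-4-(triisopropylsilyloxy)phenyl]-2,3-dihydro-1-benzofuran-3-yl]methyl 4-hydroxybenzoate | COc1cc([C@H]2Oc3c(OC)cc(Br)cc3[C@@H]2COC(=O)c2ccc(O)cc2)ccc1O[Si](C(C)C)(C(C)C)C(C)C | intermediate
18 | prop-2-yn-1-ol | C#CCO | starting material
19 | [(2S,3R)-5-(3-hydroxyprop-1-yn-1-yl)-7-methoxy-2-[3-methoxy-4-(triisopropylsilyloxy)phenyl]-2,3-dihydro-1-benzofuran-3-yl]methyl 4-hydroxybenzoate | COc1cc([C@H]2Oc3c(OC)cc(C#CCO)cc3[C@@H]2COC(=O)c2ccc(O)cc2)ccc1O[Si](C(C)C)(C(C)C)C(C)C | intermediate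
20 | [(2S,3R)-5-[(1Z)-3-hydroxyprop-1-en-1-yl]-7-methoxy-2-[3-methoxy-4-(triisopropylsilyloxy)phenyl]-2,3-dihydro-1-benzofuran-3-yl]methyl 4-hydroxybenzoate | COc1cc([C@H]2Oc3c(OC)cc(/C=C\CO)cc3[C@@H]2COC(=O)c2ccc(O)cc2)ccc1O[Si](C(C)C)(C(C)C)C(C)C | intermediate
21 | [(2S,3R)-7-methoxy-2-[3-methoxy-4-(triisopropylsilyloxy)phenyl]-5-[(1Z)-3-oxoprop-1-en-1-yl]-2,3-dihydro-1-benzofuran-3-yl]methyl 4-hydroxybenzoate | COc1cc([C@H]2Oc3c(OC)cc(/C=C\C=O)cc3[C@@H]2COC(=O)c2ccc(O)cc2)ccc1O[Si](C(C)C)(C(C)C)C(C)C | intermediate
22 | [(2S,3R)-2-(4-hydroxy-3-methoxyphenyl)-7-methoxy-5-[(1Z)-3-oxoprop-1-en-1-yl]-2,3-dihydro-1-benzofuran-3-yl]methyl 4-hydroxybenzoate | COc1cc([C@H]2Oc3c(OC)cc(/C=C\C=O)cc3[C@@H]2COC(=O)c2ccc(O)cc2)ccc1O | target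

## Step count and least certain steps

Total step count: 16. Longest linear sequence: 15 steps (from 1 through steps 1 to 4 and 6 to 16; step 5 is the one-step side branch from 6).

**Step 9 (key step, proposed new method).** The most likely failure is low turnover or poor enantioface discrimination, because a 1,2-diaryl alkene with a bulky silyl ether and an ortho-substituted ring A may not fit the confined pocket that was developed for styrenes. Hydroxymethylation of ring B para to its methoxy group and acid-induced loss of the silyl group are secondary risks. Fallback with known chemistry: from 10, the classical Prins dioxane synthesis with paraformaldehyde and an achiral strong acid (catalytic HNTf2, CH2Cl2, 0 °C) should give the racemic trans-dioxane carbonate F1. Its enantiomers are separated by preparative chromatography on a cellulose tris(3,5-dimethylphenylcarbamate) phase, and the (4R,5R) enantiomer is 12, where the route resumes.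

**Step 11.** The most likely failure is ionisation at the acetal carbon instead of the benzylic carbon, followed by capture of the methylene oxocarbenium ion by the phenol or by intermolecular formal formation. Further risks are alkylation of the electron-rich rings by the released formaldehyde and erosion of the C3 configuration by reversible loss of the C3 proton from the cation. Fallback: from 13, the methylene acetal is cleaved at the acetal carbon under non-ionising conditions (Me3SiOTf, 2,2′-bipyridyl, CH2Cl2, 0 °C; then H2O). This should give (1R,2R)-2-(5-bromo-2-hydroxy-3-methoxyphenyl)-1-[3-methoxy-4-(triisopropylsilyloxy)phenyl]propane-1,3-diol F2, free of formaldehyde and with both centres intact. Catalytic TsOH in CH2Cl2 then effects the established benzylic-cation cyclisation of such diols to the trans-dihydrobenzofuran, returning to the route at 15.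

**Step 12.** The most likely failure is competing O-alkylation of a phenolic hydroxyl group (of 16 or of the product) by the activated C9 oxygen, giving aryl ethers and oligomers. Elimination of the activated oxygen towards the 3-methylene compound is a further risk. Fallback: from 15, acylation with commercial 4-acetoxybenzoyl chloride (pyridine, DMAP cat., CH2Cl2, 0 °C) should give [(2S,3R)-5-bromo-7-methoxy-2-[3-methoxy-4-(triisopropylsilyloxy)phenyl]-2,3-dihydro-1-benzofuran-3-yl]methyl 4-acetoxybenzoate F3. Its aryl acetate is removed selectively with hydrazine hydrate in THF at 0 °C, which rejoins the route at 17.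

**Step 16.** The most likely failure is Z to E isomerisation of the enal through reversible conjugate addition of fluoride, acetate or phenoxide, or through light, during or after desilylation. Fallback: from 20, the order of the last two operations is reversed. Desilylation with Bu4NF/AcOH should give [(2S,3R)-2-(4-hydroxy-3-methoxyphenyl)-5-[(1Z)-3-hydroxyprop-1-en-1-yl]-7-methoxy-2,3-dihydro-1-benzofuran-3-yl]methyl 4-hydroxybenzoate F4, and MnO2 oxidation of its allylic alcohol as the last step leads directly to 22, so that the enal never meets fluoride.

## Further compounds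

F1 | step 9 | racemic allyl 4-bromo-2-methoxy-6-[trans-4-[3-methoxy-4-(triisopropylsilyloxy)phenyl]-1,3-dioxan-5-yl]phenyl carbonate (1:1 mixture of the 4R,5R and 4S,5S enantiomers) | COc1cc([C@@H]2OCOC[C@H]2c3cc(Br)cc(OC)c3OC(=O)OCC=C)ccc1O[Si](C(C)C)(C(C)C)C(C)C.COc1cc([C@H]2OCOC[C@@H]2c3cc(Br)cc(OC)c3OC(=O)OCC=C)ccc1O[Si](C(C)C)(C(C)C)C(C)C
F2 | step 11 | (1R,2R)-2-(5-bromo-2-hydroxy-3-methoxyphenyl)-1-[3-methoxy-4-(triisopropylsilyloxy)phenyl]propane-1,3-diol | COc1cc([C@H](O)[C@@H](CO)c2cc(Br)cc(OC)c2O)ccc1O[Si](C(C)C)(C(C)C)C(C)C
F3 | step 12 | [(2S,3R)-5-bromo-7-methoxy-2-[3-methoxy-4-(triisopropylsilyloxy)phenyl]-2,3-dihydro-1-benzofuran-3-yl]methyl 4-acetoxybenzoate | COc1cc([C@H]2Oc3c(OC)cc(Br)cc3[C@@H]2COC(=O)c2ccc(OC(C)=O)cc2)ccc1O[Si](C(C)C)(C(C)C)C(C)C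
F4 | step 16 | [(2S,3R)-2-(4-hydroxy-3-methoxyphenyl)-5-[(1Z)-3-hydroxyprop-1-en-1-yl]-7-methoxy-2,3-dihydro-1-benzofuran-3-yl]methyl 4-hydroxybenzoate | COc1cc([C@H]2Oc3c(OC)cc(/C=C\CO)cc3[C@@H]2COC(=O)c2ccc(O)cc2)ccc1O
A1 | alternative 1 | tert-butyldimethyl[[(E)-3-(4,4,5,5-tetramethyl-1,3,2-dioxaborolan-2-yl)prop-2-en-1-yl]oxy]silane | CC(C)(C)[Si](C)(C)OC/C=C/B1OC(C)(C)C(C)(C)O1
A2 | alternative 1 | [3-methoxy-4-(triisopropylsilyloxy)phenyl]lithium | [Li]c1ccc(O[Si](C(C)C)(C(C)C)C(C)C)c(OC)c1
A3 | alternative 1 | methyl 4-fluoro-3-methoxy-5-[(trifluoromethylsulfonyl)oxy]benzoate | COC(=O)c1cc(OC)c(F)c(OS(=O)(=O)C(F)(F)F)c1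
A4 | alternative 1 | methyl 3-[(1S,2R)-3-(tert-butyldimethylsilyloxy)-1-[3-methoxy-4-(triisopropylsilyloxy)phenyl]-1-(4,4,5,5-tetramethyl-1,3,2-dioxaborolan-2-yl)propan-2-yl]-4-fluoro-5-methoxybenzoate (syn boronate) | COc1cc([C@@H](B2OC(C)(C)C(C)(C)O2)[C@@H](CO[Si](C)(C)C(C)(C)C)c2cc(C(=O)OC)cc(OC)c2F)ccc1O[Si](C(C)C)(C(C)C)C(C)C
A5 | alternative 2 | methyl 4-iodo-3-methoxybenzoate | COC(=O)c1ccc(I)c(OC)c1
A6 | alternative 2 | ethyl (2R,3R)-3-[3-methoxy-4-(pivaloyloxy)phenyl]oxirane-2-carboxylate (cis) | COc1cc([C@H]2O[C@H]2C(=O)OCC)ccc1OC(=O)C(C)(C)C
A7 | alternative 2 | 3-ethyl 5-methyl (2S,3S)-7-methoxy-2-[3-methoxy-4-(pivaloyloxy)phenyl]-2,3-dihydro-1-benzofuran-3,5-dicarboxylate (trans) | COc1cc([C@H]2Oc3c(OC)cc(C(=O)OC)cc3[C@@H]2C(=O)OCC)ccc1OC(=O)C(C)(C)C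
A8 | alternative 3 | (2R)-2-(5-bromo-2-hydroxy-3-methoxyphenyl)-3-(4-hydroxy-3-methoxyphenyl)propyl 4-(triisopropylsilyloxy)benzoate | COc1cc(C[C@@H](COC(=O)c2ccc(O[Si](C(C)C)(C(C)C)C(C)C)cc2)c2cc(Br)cc(OC)c2O)ccc1O
A9 | alternative 3 | [(2S,3R)-5-bromo-2-(4-hydroxy-3-methoxyphenyl)-7-methoxy-2,3-dihydro-1-benzofuran-3-yl]methyl 4-(triisopropylsilyloxy)benzoate (trans) | COc1cc([C@H]2Oc3c(OC)cc(Br)cc3[C@@H]2COC(=O)c2ccc(O[Si](C(C)C)(C(C)C)C(C)C)cc2)ccc1O
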